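Numbering the chain C1 (Z-allylic CH2OH) to C16, everything rests on cutting C8–C9, the bond between the carbinol beside the oxirane (O, C6, C7) and the allylic CH2. The feature exploited is the C8(OH)–C9H2–C10H=C11(CH3)–C12(OH) unit, an (E)-2-methylpent-2-ene-1,5-anti-diol. One operation, an allene hydroboration–double allylboration, assembles it from three components: a four-carbon allenylboronate (C9–C11 plus methyl) is hydroborated with (dIpc)2BH, adds 4-methylpent-3-enal (C12–C16), and the resulting tertiary allylboronate allylates an α-quaternary epoxy aldehyde (C1–C8), forming C8–C9, the E olefin and both carbinol stereocentres. The epoxy aldehyde comes from nerol by Sharpless epoxidation.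

Key step: step 11

Remark: locants C1–C16 are those of the target chain defined above. (dIpc)2BH is (−)-diisopinocampheylborane from (+)-α-pinene, B([C@@H]1C[C@@H]2C[C@H]([C@H]1C)C2(C)C)[C@@H]1C[C@@H]2C[C@H]([C@H]1C)C2(C)C, taken as a purchased reagent like TOM-Cl and B2pin2.

Step 1
Reactants: 1 nerol
Product: 2 neryl TBS ether (tert-butyl{[(2Z)-3,7-dimethylocta-2,6-dien-1-yl]oxy}dimethylsilane)
Conditions: TBSCl, imidazole, CH2Cl2, 0 °C → rt
Reagents that add atoms: TBSCl, CC(C)(C)[Si](C)(C)Cl
Why: Imidazole-promoted O-silylation of the primary allylic alcohol should be clean and leaves both olefins and the Z geometry untouched.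

Step 2
Reactants: 2 neryl TBS ether
Product: 4 (4Z)-6-[(tert-butyldimethylsilyl)oxy]-4-methylhex-4-enal, via racemic terminal epoxide 3 (not isolated)
Conditions: mCPBA (1.0 equiv), NaHCO3, CH2Cl2, −20 → 0 °C; then H5IO6, THF/H2O, 0 °C
Reagents that add atoms: mCPBA, OOC(=O)c1cccc(Cl)c1
Why: Prilezhaev epoxidation should take the remote 6,7-olefin because the 2,3-olefin is deactivated by the allylic silyloxy group, and periodic acid then hydrolyses the epoxide and cleaves the glycol to the aldehyde and acetone without touching the Z olefin.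

Step 3
Reactants: 5 triethyl phosphonoacetate
Product: 6 ethyl 2-(diethoxyphosphoryl)-3-[(triisopropylsilyl)oxy]propanoate (racemic)
Conditions: NaH, THF, 0 °C; then TOM-Cl, 0 °C → rt
Reagents that add atoms: (triisopropylsiloxy)methyl chloride (TOM-Cl), ClCO[Si](C(C)C)(C(C)C)C(C)C
Why: Malonate-type C-alkylation of the stabilised phosphonoacetate carbanion with the reactive α-chloro ether installs the silyl-protected hydroxymethyl carbon.

Step 4
Reactants: 6 phosphonate; 4 aldehyde
Product: 7 ethyl (2E,6Z)-8-[(tert-butyldimethylsilyl)oxy]-6-methyl-2-{[(triisopropylsilyl)oxy]methyl}octa-2,6-dienoate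
Conditions: NaH, THF, 0 °C; then 4, 0 °C → rt
Reagents that add atoms: none
Why: Horner–Wadsworth–Emmons olefination with an α-substituted phosphonoacetate should favour the (E)-enoate (chain trans to the ester, cis to CH2OTIPS) through reversible adduct formation; the minor Z isomer is removed by chromatography.

Step 5
Reactants: 7 enoate
Product: 8 (2Z,6Z)-8-[(tert-butyldimethylsilyl)oxy]-6-methyl-2-{[(triisopropylsilyl)oxy]methyl}octa-2,6-dien-1-ol
Conditions: DIBAL-H (2.5 equiv), CH2Cl2, −78 °C; Rochelle salt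
Reagents that add atoms: none
Why: DIBAL-H 1,2-reduction of the enoate gives the allylic alcohol with retention of olefin geometry (free CH2OH trans to the chain), and the silyl ethers are inert.

Step 6
Reactants: 8 allylic alcohol
Product: 9 [(2R,3S)-3-{(3Z)-5-[(tert-butyldimethylsilyl)oxy]-3-methylpent-3-en-1-yl}-2-{[(triisopropylsilyl)oxy]methyl}oxiran-2-yl]methanol
Conditions: Ti(Oi-Pr)4 (10 mol %), L-(+)-DET (12 mol %), TBHP, 4 Å MS, CH2Cl2, −20 °C
Reagents that add atoms: tert-butyl hydroperoxide, CC(C)(C)OO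
Why: Sharpless asymmetric epoxidation of the E-type trisubstituted allylic alcohol with the L-(+)-tartrate catalyst should deliver oxygen to the face that sets the oxirane carbons later called C6 and C7 (both S in the target; 2R,3S in 9 only through priority changes), while the silyl-protected olefin has no directing hydroxyl.

Step 7
Reactants: 9 epoxy alcohol
Product: 10 (2R,3S)-3-{(3Z)-5-[(tert-butyldimethylsilyl)oxy]-3-methylpent-3-en-1-yl}-2-{[(triisopropylsilyl)oxy]methyl}oxirane-2-carbaldehyde
Conditions: Dess–Martin periodinane, NaHCO3, CH2Cl2, 0 °C → rt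
Reagents that add atoms: none
Why: Buffered Dess–Martin oxidation gives the α-quaternary epoxy aldehyde, which has no α-hydrogen and so cannot epimerise.

Step 8
Reactants: 11 4-methylpent-3-en-1-ol
Product: 12 4-methylpent-3-enal
Conditions: Dess–Martin periodinane, NaHCO3, CH2Cl2, 0 °C; used at once as a solution
Reagents that add atoms: none
Why: Buffered Dess–Martin oxidation under neutral conditions should avoid migration of the β,γ-olefin into conjugation.

Step 9
Reactants: 13 but-2-yn-1-ol
Product: 14 but-2-yn-1-yl methyl carbonate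
Conditions: ClCO2Me, pyridine, CH2Cl2, 0 °C
Reagents that add atoms: methyl chloroformate, COC(=O)Cl
Why: O-acylation with the chloroformate gives the propargylic carbonate leaving group.

Step 10
Reactants: 14 carbonate
Product: 15 2-(buta-2,3-dien-2-yl)-4,4,5,5-tetramethyl-1,3,2-dioxaborolane
Conditions: B2pin2, CuCl (10 mol %), Xantphos (10 mol %), KOt-Bu (10 mol %), THF, rt
Reagents that add atoms: bis(pinacolato)diboron, CC1(C)OB(OC1(C)C)B1OC(C)(C)C(C)(C)O1
Why: Copper(I)–boryl SN2′ substitution of the propargylic carbonate places boron on the methyl-bearing alkyne carbon and gives the 1,1-disubstituted allenylboronate with loss of CO2 and methoxide.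

Step 11
Reactants: 15 allenylboronate; 12 4-methylpent-3-enal; 10 epoxy aldehyde
Product: 20 (2Z,6S,7S,8S,10E,12R)-1-[(tert-butyldimethylsilyl)oxy]-6,7-epoxy-3,11,15-trimethyl-7-{[(triisopropylsilyl)oxy]methyl}hexadeca-2,10,14-triene-8,12-diol, via kinetic allylborane 16 (not isolated), via equilibrated allylborane 17 (not isolated), via tertiary allylboronate 18 (not isolated), via mixed boron ester 19 (not isolated)
Conditions: (dIpc)2BH (1.0 equiv), toluene, 0 °C, 2 h; 85 °C, 1.5 h; −78 °C, 12 (0.95 equiv), 4 h; 10 (0.7 equiv), −78 °C → rt, 36 h; pH 7 buffer, MeOH, 30% H2O2, 0 °C → rt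
Reagents that add atoms: none
Why: Hydroboration of the unsubstituted C=C of 15 puts boron on the terminal carbon to give γ-boryl allylborane 16, which on heating equilibrates by reversible 1,3-boratropic shifts to the more stable isomer 17 (Bpin trans to CH2B); the sequence is the known allene hydroboration–double allylboration, a three-component coupling. 17 adds 12 through a chair Zimmerman–Traxler transition state in which the (dIpc)2B group directs attack to the Si face (C12 = R) and the trans-Bpin sits equatorial, so 18 carries O and Bpin anti at the tertiary boronate centre. 18 then allylates 10 through a second chair with the bulky CH(OBIpc2)R group equatorial and the methyl axial, which forms C8–C9, gives the (E)-C10=C11 olefin and transfers the boronate chirality to C8 (S, 1,5-anti to C12). No ring is closed. The step needs E over Z and the 8S face: the size difference between methyl and the borinate-bearing carbon should secure the former, and the latter is reagent-controlled and reinforced by the Cornforth-type preference of the epoxy aldehyde for addition anti to the oxirane oxygen. No Lewis acid is present, so the oxirane and silyl ethers should survive, and buffered peroxide work-up cleaves both B–O bonds.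

Step 12
Reactants: 20 bis-silyl diol
Product: 21 (2Z,6S,7S,8S,10E,12R)-6,7-epoxy-7-(hydroxymethyl)-3,11,15-trimethylhexadeca-2,10,14-triene-1,8,12-triol (target)
Conditions: TBAF/AcOH (1:1), THF, 0 °C → rt
Reagents that add atoms: none
Why: Fluoride-mediated desilylation removes both primary silyl ethers; acetic acid buffering should suppress alkoxide-driven Payne rearrangement of the α-hydroxy oxirane, and no stereocentre is touched.

Compound list

1 | nerol, (2Z)-3,7-dimethylocta-2,6-dien-1-ol | CC(C)=CCC/C(C)=C\CO | starting material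
2 | tert-butyl{[(2Z)-3,7-dimethylocta-2,6-dien-1-yl]oxy}dimethylsilane | CC(C)=CCC/C(C)=C\CO[Si](C)(C)C(C)(C)C | intermediate
3 | tert-butyl{[(2Z)-5-(3,3-dimethyloxiran-2-yl)-3-methylpent-2-en-1-yl]oxy}dimethylsilane (racemic) | CC1(C)OC1CC/C(C)=C\CO[Si](C)(C)C(C)(C)C | intermediate
4 | (4Z)-6-[(tert-butyldimethylsilyl)oxy]-4-methylhex-4-enal | O=CCC/C(C)=C\CO[Si](C)(C)C(C)(C)C | intermediate
5 | triethyl phosphonoacetate | CCOC(=O)CP(=O)(OCC)OCC | starting material
6 | ethyl 2-(diethoxyphosphoryl)-3-[(triisopropylsilyl)oxy]propanoate (racemic) | CCOC(=O)C(CO[Si](C(C)C)(C(C)C)C(C)C)P(=O)(OCC)OCC | intermediate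
7 | ethyl (2E,6Z)-8-[(tert-butyldimethylsilyl)oxy]-6-methyl-2-{[(triisopropylsilyl)oxy]methyl}octa-2,6-dienoate | CCOC(=O)/C(CO[Si](C(C)C)(C(C)C)C(C)C)=C/CC/C(C)=C\CO[Si](C)(C)C(C)(C)C | intermediate
8 | (2Z,6Z)-8-[(tert-butyldimethylsilyl)oxy]-6-methyl-2-{[(triisopropylsilyl)oxy]methyl}octa-2,6-dien-1-ol | OC/C(CO[Si](C(C)C)(C(C)C)C(C)C)=C/CC/C(C)=C\CO[Si](C)(C)C(C)(C)C | intermediate
9 | [(2R,3S)-3-{(3Z)-5-[(tert-butyldimethylsilyl)oxy]-3-methylpent-3-en-1-yl}-2-{[(triisopropylsilyl)oxy]methyl}oxiran-2-yl]methanol | OC[C@]1(CO[Si](C(C)C)(C(C)C)C(C)C)O[C@H]1CC/C(C)=C\CO[Si](C)(C)C(C)(C)C | intermediate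
10 | (2R,3S)-3-{(3Z)-5-[(tert-butyldimethylsilyl)oxy]-3-methylpent-3-en-1-yl}-2-{[(triisopropylsilyl)oxy]methyl}oxirane-2-carbaldehyde | O=C[C@]1(CO[Si](C(C)C)(C(C)C)C(C)C)O[C@H]1CC/C(C)=C\CO[Si](C)(C)C(C)(C)C | intermediate
11 | 4-methylpent-3-en-1-ol | CC(C)=CCCO | starting material
12 | 4-methylpent-3-enal | CC(C)=CCC=O | intermediate
13 | but-2-yn-1-ol | CC#CCO | starting material
14 | but-2-yn-1-yl methyl carbonate | CC#CCOC(=O)OC | intermediate
15 | 2-(buta-2,3-dien-2-yl)-4,4,5,5-tetramethyl-1,3,2-dioxaborolane | CC(=C=C)B1OC(C)(C)C(C)(C)O1 | intermediate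
16 | bis(dIpc)[3-(pinacolboryl)but-2-en-1-yl]borane, Bpin cis to CH2B (kinetic isomer) | C/C(B1OC(C)(C)C(C)(C)O1)=C/CB([C@@H]1C[C@@H]2C[C@H]([C@H]1C)C2(C)C)[C@@H]1C[C@@H]2C[C@H]([C@H]1C)C2(C)C | intermediate
17 | bis(dIpc)[3-(pinacolboryl)but-2-en-1-yl]borane, Bpin trans to CH2B (equilibrated isomer) | C/C(B1OC(C)(C)C(C)(C)O1)=C\CB([C@@H]1C[C@@H]2C[C@H]([C@H]1C)C2(C)C)[C@@H]1C[C@@H]2C[C@H]([C@H]1C)C2(C)C | intermediate
18 | (3R,4R)-3,7-dimethyl-3-(pinacolboryl)octa-1,6-dien-4-yl bis(dIpc)borinate | CC(C)=CC[C@@H](OB([C@@H]1C[C@@H]2C[C@H]([C@H]1C)C2(C)C)[C@@H]1C[C@@H]2C[C@H]([C@H]1C)C2(C)C)[C@@](C)(B1OC(C)(C)C(C)(C)O1)C=C | intermediate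
19 | 20 carrying O–B(dIpc)2 at C12 and O–Bpin at C8 | CC(C)=CC[C@@H](OB([C@@H]1C[C@@H]2C[C@H]([C@H]1C)C2(C)C)[C@@H]1C[C@@H]2C[C@H]([C@H]1C)C2(C)C)/C(C)=C/C[C@H](OB1OC(C)(C)C(C)(C)O1)[C@]1(CO[Si](C(C)C)(C(C)C)C(C)C)O[C@H]1CC/C(C)=C\CO[Si](C)(C)C(C)(C)C | intermediate
20 | (2Z,6S,7S,8S,10E,12R)-1-[(tert-butyldimethylsilyl)oxy]-6,7-epoxy-3,11,15-trimethyl-7-{[(triisopropylsilyl)oxy]methyl}hexadeca-2,10,14-triene-8,12-diol | CC(C)=CC[C@@H](O)/C(C)=C/C[C@H](O)[C@]1(CO[Si](C(C)C)(C(C)C)C(C)C)O[C@H]1CC/C(C)=C\CO[Si](C)(C)C(C)(C)C | intermediate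
21 | (2Z,6S,7S,8S,10E,12R)-6,7-epoxy-7-(hydroxymethyl)-3,11,15-trimethylhexadeca-2,10,14-triene-1,8,12-triol | CC(C)=CC[C@@H](O)/C(C)=C/C[C@H](O)[C@]1(CO)O[C@H]1CC/C(C)=C\CO | target

Total step count: 12. Longest linear sequence: 8 steps (1, 2, 4, 5, 6, 7, 11, 12, from nerol).

Steps most likely to fail

1. Step 11. The second allylboration joins a tertiary allylboronate to an α-quaternary aldehyde and may be slow. This would let the wrong α-substituent go axial (Z olefin with the C8 epimer), and incomplete thermal equilibration of the allylborane would carry the kinetic isomer into the 1,5-syn/E series. The fallback sets out from 10 and 15 (with 12 as the third piece) and comes back at 20. A chiral-phosphoric-acid-catalysed SE2′ propargylation of 10 with 15 (toluene, 4 Å MS, −20 °C) forms the same C8–C9 bond and should give the homopropargylic alcohol F1 with 8S, catalyst control being matched with the anti preference of the epoxy aldehyde. Hydrozirconation of the 2-alkyne with excess Cp2Zr(H)Cl (zirconium at the methyl-bearing carbon), transmetalation with Me2Zn and addition to 12 should give the (E)-allylic alcohol as a C12-epimer mixture F2. MnO2 oxidises only the allylic hydroxyl to the enone F3, and Corey–Bakshi–Shibata reduction with (S)-Me-CBS/catecholborane should install 12R and return to 20.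

2. Step 4. The α-branched phosphonate anion may give poor E/Z control or lose silanolate by β-elimination before it olefinates. The fallback sets out from 4 and comes back at 7. Ethyl 3-[(triisopropylsilyl)oxy]propanoate F4 (from ethyl 3-hydroxypropanoate, TIPSCl and imidazole) is deprotonated with LDA at −78 °C and added to 4 to give the aldol adduct F5 as a diastereomer mixture. Mesylation (MsCl, Et3N) followed by DBU-induced E1cB elimination should give the thermodynamically favoured (E)-enoate 7.

3. Step 2. Competing epoxidation of the 2,3-olefin, or acid-induced loss of the allylic silyl ether during the periodic acid cleavage, may erode the aldehyde. The fallback sets out from 2 and comes back at 4 directly: ozonolysis with one equivalent of ozone (Sudan III end point) in CH2Cl2/pyridine at −78 °C, then Me2S, cleaves the more electron-rich remote olefin without an epoxide intermediate.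

Further compounds

F1 | step 11 | (1S)-1-[(2S,3S)-3-{(3Z)-5-[(tert-butyldimethylsilyl)oxy]-3-methylpent-3-en-1-yl}-2-{[(triisopropylsilyl)oxy]methyl}oxiran-2-yl]pent-3-yn-1-ol | CC#CC[C@H](O)[C@]1(CO[Si](C(C)C)(C(C)C)C(C)C)O[C@H]1CC/C(C)=C\CO[Si](C)(C)C(C)(C)C
F2 | step 11 | C12-epimer mixture of 20 | CC(C)=CCC(O)/C(C)=C/C[C@H](O)[C@]1(CO[Si](C(C)C)(C(C)C)C(C)C)O[C@H]1CC/C(C)=C\CO[Si](C)(C)C(C)(C)C
F3 | step 11 | (2Z,6S,7S,8S,10E)-1-[(tert-butyldimethylsilyl)oxy]-6,7-epoxy-8-hydroxy-3,11,15-trimethyl-7-{[(triisopropylsilyl)oxy]methyl}hexadeca-2,10,14-trien-12-one | CC(C)=CCC(=O)/C(C)=C/C[C@H](O)[C@]1(CO[Si](C(C)C)(C(C)C)C(C)C)O[C@H]1CC/C(C)=C\CO[Si](C)(C)C(C)(C)C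
F4 | step 4 | ethyl 3-[(triisopropylsilyl)oxy]propanoate | CCOC(=O)CCO[Si](C(C)C)(C(C)C)C(C)C
F5 | step 4 | ethyl (6Z)-8-[(tert-butyldimethylsilyl)oxy]-3-hydroxy-6-methyl-2-{[(triisopropylsilyl)oxy]methyl}oct-6-enoate (diastereomer mixture) | CCOC(=O)C(CO[Si](C(C)C)(C(C)C)C(C)C)C(O)CC/C(C)=C\CO[Si](C)(C)C(C)(C)C
F0 | step 2 | none | none
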